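**Retrosynthetic overview**

- The strategy rests on one feature: the target is two 4-(4-hydroxyphenyl)chroman-2-ones joined C3–C3'. Each pyranone ring (O1–C2–C3–C4–C4a–C8a and its primed twin) is an aryl 4-hydroxycinnamate folded onto its own ester aryl ring, and C2–C3–C3'–C2' is a succinate.
- Key disconnection: C4–C4a and C4'–C4a', a twofold intramolecular Friedel–Crafts hydroarylation of the achiral mixed diaryl (2E,3E)-2,3-bis(4-methoxybenzylidene)succinate. One closure is catalyst-controlled; the other three stereocentres follow by substrate relay.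
- The diester comes from the bis(arylidene)succinic anhydride, opened by 3,5-dimethoxyphenol and then esterified through the acyl chloride with 2,3,4,5-tetramethoxyphenol (from 1,2,3,4-tetramethoxybenzene by formylation and Baeyer–Villiger oxidation). The diacid comes from two Stobbe condensations of dimethyl succinate with 4-methoxybenzaldehyde.
- Ring order: the 5,7-dimethoxy pyranone ring closes first (more nucleophilic arene), the 5,6,7,8-tetramethoxy pyranone ring second in the same flask. Global O-demethylation ends the route.

Key step: step 9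

Assumption: in chroman-2-one numbering the target is (3S,4R,3'S,4'R), cis at C3/C4 and at C3'/C4'; the sense of induction of the chiral acid cannot be predicted, so the catalyst antipode that gives 4R in the first closure is taken after testing both.

**Route**

Step 1
Reactants: 1 dimethyl succinate; 2 4-methoxybenzaldehyde
Product: 3 (E)-3-(methoxycarbonyl)-4-(4-methoxyphenyl)but-3-enoic acid
Conditions: NaOMe (1.3 equiv), MeOH, reflux; then aq. HCl
Reagents that add atoms: none
Why: Stobbe condensation: the succinate enolate adds to the aldehyde, the aldolate lactonises onto the distal ester, and base-induced ring opening gives the half-ester with the aryl group trans to the conjugated ester (E) for steric reasons.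

Step 2
Reactants: 3 (E)-3-(methoxycarbonyl)-4-(4-methoxyphenyl)but-3-enoic acid
Product: 4 dimethyl (E)-2-(4-methoxybenzylidene)succinate
Conditions: MeOH, H2SO4 (cat.), reflux
Reagents that add atoms: methanol, CO
Why: Fischer esterification of the non-conjugated acid restores a CH2 flanked by an ester, which the second condensation needs because a carboxylate cannot be enolised; the alkene is untouched.

Step 3
Reactants: 4 dimethyl (E)-2-(4-methoxybenzylidene)succinate; 2 4-methoxybenzaldehyde
Product: 6 (2E,3E)-2,3-bis(4-methoxybenzylidene)succinic acid, via methyl hydrogen bis(arylidene)succinate 5 (not isolated)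
Conditions: NaOMe, MeOH, reflux; then aq. NaOH, reflux; HCl; recrystallisation, amber glassware
Reagents that add atoms: sodium hydroxide, [Na+].[OH-] (one carboxyl oxygen of 6)
Why: A second Stobbe condensation at the remaining CH2 (same aldol–lactonisation–ring-opening course, E alkene again favoured) and in-flask saponification of the surviving methyl ester should give the diacid, and crystallisation removes any E,Z isomer.

Step 4
Reactants: 6 (2E,3E)-2,3-bis(4-methoxybenzylidene)succinic acid
Product: 7 (3E,4E)-3,4-bis(4-methoxybenzylidene)dihydrofuran-2,5-dione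
Conditions: Ac2O, 60 °C, dark; evaporate
Reagents that add atoms: none
Why: Cyclodehydration of a 1,4-dicarboxylic acid to its five-membered anhydride through the mixed acetic anhydride (classical fulgide formation), which leaves both E alkenes unchanged when light is excluded.

Step 5
Reactants: 7 (3E,4E)-3,4-bis(4-methoxybenzylidene)dihydrofuran-2,5-dione; 8 3,5-dimethoxyphenol
Product: 9 3,5-dimethoxyphenyl hydrogen (2E,3E)-2,3-bis(4-methoxybenzylidene)succinate
Conditions: Et3N (1.2 equiv), DMAP (cat.), CH2Cl2, 0 °C → rt, dark; cold 1 M HCl
Reagents that add atoms: none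
Why: DMAP-catalysed ring opening of a cyclic anhydride by a phenol; the anhydride is symmetrical so only one half-ester can form, and with a single phenol in the flask any reversible re-closure is harmless.

Step 6
Reactants: 10 1,2,3,4-tetramethoxybenzene
Product: 12 2,3,4,5-tetramethoxybenzaldehyde, via aryllithium 11 (not isolated)
Conditions: n-BuLi, TMEDA, THF, 0 °C; DMF, 0 °C → rt; aq. HCl
Reagents that add atoms: N,N-dimethylformamide, CN(C)C=O (formyl group); n-butyllithium, [Li]CCCC (lithium of 11 only)
Why: Methoxy-directed ortho-lithiation (the two ring C–H positions are equivalent) followed by formylation of the aryllithium with DMF.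

Step 7
Reactants: 12 2,3,4,5-tetramethoxybenzaldehyde
Product: 14 2,3,4,5-tetramethoxyphenol, via aryl formate 13 (not isolated)
Conditions: mCPBA, CH2Cl2, 0 °C → rt; Na2S2O3 wash; then K2CO3 (cat.), MeOH, rt
Reagents that add atoms: mCPBA, O=C(OO)c1cccc(Cl)c1 (phenol oxygen)
Why: Baeyer–Villiger oxidation in its Dakin sense: the electron-rich aryl group migrates in the Criegee adduct to give the aryl formate, and methanolysis frees this easily oxidised phenol only after the peracid has been destroyed.

Step 8
Reactants: 9 3,5-dimethoxyphenyl hydrogen (2E,3E)-2,3-bis(4-methoxybenzylidene)succinate; 14 2,3,4,5-tetramethoxyphenol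
Product: 16 1-(3,5-dimethoxyphenyl) 4-(2,3,4,5-tetramethoxyphenyl) (2E,3E)-2,3-bis(4-methoxybenzylidene)succinate, via acid chloride 15 (not isolated)
Conditions: (COCl)2, DMF (cat.), CH2Cl2, 0 °C → rt, evaporate; then 14, pyridine, CH2Cl2, 0 °C → rt, dark
Reagents that add atoms: oxalyl chloride, O=C(Cl)C(=O)Cl (chlorine of 15 only)
Why: Acyl chloride formation and nucleophilic acyl substitution by the phenol; the acid is activated in its neutral form, so no carboxylate is present that could expel the first aryloxy group through the cyclic anhydride and scramble the two esters.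

Step 9
Reactants: 16 1-(3,5-dimethoxyphenyl) 4-(2,3,4,5-tetramethoxyphenyl) (2E,3E)-2,3-bis(4-methoxybenzylidene)succinate
Product: 20 (3S,4R,3'S,4'R)-5,5',6',7,7',8'-hexamethoxy-4,4'-bis(4-methoxyphenyl)-[3,3'-bichromane]-2,2'-dione (octa-O-methyl ether of the target), via first cyclic enol 17 (not isolated), via monolactone cinnamate 18 (not isolated), via second cyclic enol 19 (not isolated)
Conditions: chiral imidodiphosphorimidate (IDPi) Brønsted acid HN[P(=NSO2CF3)(O2Ar*)]2, C74H33F30N3O8P2S2, O2Ar* = 3,3'-bis[3,5-bis(trifluoromethyl)phenyl]-1,1'-binaphthalene-2,2'-diolate (10 mol %), dry CHCl3 (0.01 M), −40 °C → 0 °C, Ar, dark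
Reagents that add atoms: none
Why: Proposed new method: the acid protonates a cinnamate carbonyl of 16 to a quinone-methide-like 4-methoxybenzyl cation held in the chiral anion, the ortho carbon of that ester's own aryl ring attacks the benzylic carbon in a Friedel–Crafts step that closes the first pyranone ring 6-endo-trig (C4–C4a) to enol 17, C3 is protonated to give 18, and the same events on the second cinnamate close the second pyranone ring 6-endo-trig (C4'–C4a') through enol 19. The closest known reaction types are the strong-acid cyclisation of aryl cinnamates to 4-aryl-3,4-dihydrocoumarins and chiral-Brønsted-acid hydroarylation of activated styrenes; an enantioselective twofold version on an α-branched bis-cinnamate is not known. C4 (R) is set by the catalyst, whose pocket leaves one face of the first benzylic carbon open to the 3,5-dimethoxyphenyl ring, the more nucleophilic of the two arenes. C4' (R) is set by the substrate: in 18 allylic 1,3-strain between the anisyl group on C4' and C3 holds the C3–H bond in the alkene plane, so the tetramethoxyphenyl ring adds to the face anti to the diarylmethine carbon C4, a sense the catalyst can reinforce. C3 and C3' (both S) are set by kinetic protonation of enols 17 and 19 on the face away from the neighbouring C4 or C4' aryl group, which the peri 5-methoxy group forces pseudoaxial, and this gives the cis C3/C4 and C3'/C4' relations. The step needs lactone closure to win over attack of one anisyl ring on the other cinnamate (aryldihydronaphthalene formation) and over C4' protonation of dienol 17; the substrate secures this because the ester rings attack through carbons ortho and para to methoxy groups while the anisyl ortho carbons are meta to their methoxy group, and because protonation of 17 at C3 keeps the second cinnamate conjugated.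

Step 10
Reactants: 20 octa-O-methyl ether of the target
Product: 21 (3S,4R,3'S,4'R)-5,5',6',7,7',8'-hexahydroxy-4,4'-bis(4-hydroxyphenyl)-[3,3'-bichromane]-2,2'-dione (target)
Conditions: BBr3 (20 equiv), CH2Cl2, −78 °C → 0 °C, Ar; degassed ice/1 M HCl; EtOAc; reverse-phase chromatography (H2O/MeCN, 0.1% HCO2H)
Reagents that add atoms: none
Why: Lewis-acid ether cleavage (BBr3 complexation, bromide attack on methyl, hydrolysis of the aryl borates) should remove all eight methyl groups while the aryl lactones stay closed, and the cold, acidic, oxygen-free work-up avoids enolisation at C3/C3' and autoxidation of the pentaoxygenated ring, so no stereocentre is touched.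

**Compound list**

1 | dimethyl succinate | COC(=O)CCC(=O)OC | starting material
2 | 4-methoxybenzaldehyde | COc1ccc(C=O)cc1 | starting material
3 | (E)-3-(methoxycarbonyl)-4-(4-methoxyphenyl)but-3-enoic acid | COC(=O)/C(=C/c1ccc(OC)cc1)CC(=O)O | intermediate
4 | dimethyl (E)-2-(4-methoxybenzylidene)succinate | COC(=O)/C(=C/c1ccc(OC)cc1)CC(=O)OC | intermediate
5 | methyl hydrogen (2E,3E)-2,3-bis(4-methoxybenzylidene)succinate (not isolated) | COC(=O)/C(=C/c1ccc(OC)cc1)C(=C\c1ccc(OC)cc1)/C(=O)O | intermediate
6 | (2E,3E)-2,3-bis(4-methoxybenzylidene)succinic acid | OC(=O)/C(=C/c1ccc(OC)cc1)C(=C\c1ccc(OC)cc1)/C(=O)O | intermediate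
7 | (3E,4E)-3,4-bis(4-methoxybenzylidene)dihydrofuran-2,5-dione | O=C1OC(=O)/C(=C/c2ccc(OC)cc2)/C1=C\c1ccc(OC)cc1 | intermediate
8 | 3,5-dimethoxyphenol | COc1cc(O)cc(OC)c1 | starting material
9 | 3,5-dimethoxyphenyl hydrogen (2E,3E)-2,3-bis(4-methoxybenzylidene)succinate | COc1cc(OC)cc(OC(=O)/C(=C/c2ccc(OC)cc2)C(=C\c2ccc(OC)cc2)/C(=O)O)c1 | intermediate
10 | 1,2,3,4-tetramethoxybenzene | COc1ccc(OC)c(OC)c1OC | starting material
11 | (2,3,4,5-tetramethoxyphenyl)lithium (not isolated) | [Li]c1cc(OC)c(OC)c(OC)c1OC | intermediate
12 | 2,3,4,5-tetramethoxybenzaldehyde | O=Cc1cc(OC)c(OC)c(OC)c1OC | intermediate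
13 | 2,3,4,5-tetramethoxyphenyl formate (not isolated) | O=COc1cc(OC)c(OC)c(OC)c1OC | intermediate
14 | 2,3,4,5-tetramethoxyphenol | Oc1cc(OC)c(OC)c(OC)c1OC | intermediate
15 | 3,5-dimethoxyphenyl (2E,3E)-3-(chlorocarbonyl)-2-(4-methoxybenzylidene)-4-(4-methoxyphenyl)but-3-enoate (acid chloride of 9, not isolated) | COc1cc(OC)cc(OC(=O)/C(=C/c2ccc(OC)cc2)C(=C\c2ccc(OC)cc2)/C(=O)Cl)c1 | intermediate
16 | 1-(3,5-dimethoxyphenyl) 4-(2,3,4,5-tetramethoxyphenyl) (2E,3E)-2,3-bis(4-methoxybenzylidene)succinate | COc1cc(OC)cc(OC(=O)/C(=C/c2ccc(OC)cc2)C(=C\c2ccc(OC)cc2)/C(=O)Oc2cc(OC)c(OC)c(OC)c2OC)c1 | intermediate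
17 | 2,3,4,5-tetramethoxyphenyl (2E)-2-[(4R)-2-hydroxy-5,7-dimethoxy-4-(4-methoxyphenyl)-4H-chromen-3-yl]-3-(4-methoxyphenyl)prop-2-enoate (not isolated) | OC1=C(C(=C\c2ccc(OC)cc2)/C(=O)Oc2cc(OC)c(OC)c(OC)c2OC)[C@H](c2ccc(OC)cc2)c2c(OC)cc(OC)cc2O1 | intermediate
18 | 2,3,4,5-tetramethoxyphenyl (2E)-2-[(3S,4R)-5,7-dimethoxy-4-(4-methoxyphenyl)-2-oxochroman-3-yl]-3-(4-methoxyphenyl)prop-2-enoate (not isolated) | O=C1Oc2cc(OC)cc(OC)c2[C@@H](c2ccc(OC)cc2)[C@H]1C(=C\c1ccc(OC)cc1)/C(=O)Oc1cc(OC)c(OC)c(OC)c1OC | intermediate
19 | (3S,4R)-3-[(4R)-2-hydroxy-5,6,7,8-tetramethoxy-4-(4-methoxyphenyl)-4H-chromen-3-yl]-5,7-dimethoxy-4-(4-methoxyphenyl)chroman-2-one (not isolated) | O=C1Oc2cc(OC)cc(OC)c2[C@@H](c2ccc(OC)cc2)[C@H]1C1=C(O)Oc2c(OC)c(OC)c(OC)c(OC)c2[C@H]1c1ccc(OC)cc1 | intermediate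
20 | (3S,4R,3'S,4'R)-5,5',6',7,7',8'-hexamethoxy-4,4'-bis(4-methoxyphenyl)-[3,3'-bichromane]-2,2'-dione | O=C1Oc2cc(OC)cc(OC)c2[C@@H](c2ccc(OC)cc2)[C@H]1[C@H]1C(=O)Oc2c(OC)c(OC)c(OC)c(OC)c2[C@H]1c1ccc(OC)cc1 | intermediate
21 | (3S,4R,3'S,4'R)-5,5',6',7,7',8'-hexahydroxy-4,4'-bis(4-hydroxyphenyl)-[3,3'-bichromane]-2,2'-dione | O=C1Oc2cc(O)cc(O)c2[C@@H](c2ccc(O)cc2)[C@H]1[C@H]1C(=O)Oc2c(O)c(O)c(O)c(O)c2[C@H]1c1ccc(O)cc1 | target

**Step count**

Total: 10 steps. Longest linear sequence: 8 steps (steps 1–5, 8, 9, 10); steps 6 and 7 form the side branch that joins at step 8.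

**Steps most likely to fail**

1. Step 9 (key step). The acid may be too weak or too confined to activate the α-branched cinnamates of so large a substrate, and facial discrimination at the first benzylic carbon may be poor. The relay may leak if 18 reacts through a rotamer other than the one with C3–H in the alkene plane. Re-enolisation of 18 or 20 would erode the cis C3 centres, and intermolecular alkylation at the carbon between the two methoxy groups of the dimethoxyphenyl ring may compete. The fallback sets out from 16 and uses the known strong-acid cyclisation of aryl cinnamates with an achiral acid (CF3CO2H in CH2Cl2, rt). The substrate-based relay and the cis protonations do not depend on the chiral acid, so the same relative configuration is expected as a racemate: 20 together with its mirror image, the (3R,4S,3'R,4'S)-octa-O-methyl ether F1. The two are separated by preparative chromatography on a chiral stationary phase, and the route is rejoined at 20.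

2. Step 10. Cleavage of eight ethers may stall at partial methyl ethers, and the free pentaoxygenated ring may autoxidise during work-up and chromatography. Prolonged contact with the Lewis acid and HBr may also enolise the lactones and epimerise C3/C3'. The fallback sets out from 20 and changes the isolation approach to derivatise, purify and release. After the BBr3 cleavage the crude polyphenol is not isolated but acetylated at once under acid catalysis (Ac2O, cat. H2SO4, 0 °C, Ar) to the air-stable octa-O-acetate F2. This is purified on silica or by crystallisation, where partially methylated material is removed. It is then deacetylated under acidic, oxygen-free conditions (degassed 3 M HCl/acetone, 45 °C), which favour the closed lactones and avoid base at C3/C3', and the route is rejoined at 21.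

3. Step 8. The first aryloxy group may migrate or be lost through re-closure to the anhydride or through the cyclic pseudo-chloride form of 15, which would give the two symmetrical diesters beside 16. Acylation of the ortho-methoxylated phenol by the hindered α-branched acyl chloride may also be slow. The fallback sets out from 9 and 10 and forms the second ester by C(aryl)–O bond formation instead of acyl substitution. Compound 10 is lithiated as in step 6 and quenched with B(OMe)3 and aqueous acid to give (2,3,4,5-tetramethoxyphenyl)boronic acid F3. A Chan–Lam esterification of acid 9 with this boronic acid (Cu(OTf)2, urea, EtOAc, 60 °C, air) then gives 16. No second free phenol is present, so aryloxy exchange cannot produce symmetrical diesters.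

**Further compounds**

F1 | step 9 | (3R,4S,3'R,4'S)-5,5',6',7,7',8'-hexamethoxy-4,4'-bis(4-methoxyphenyl)-[3,3'-bichromane]-2,2'-dione (enantiomer of 20) | O=C1Oc2cc(OC)cc(OC)c2[C@H](c2ccc(OC)cc2)[C@@H]1[C@@H]1C(=O)Oc2c(OC)c(OC)c(OC)c(OC)c2[C@@H]1c1ccc(OC)cc1
F2 | step 10 | (3S,4R,3'S,4'R)-4,4'-bis(4-acetoxyphenyl)-2,2'-dioxo-[3,3'-bichromane]-5,5',6',7,7',8'-hexayl hexaacetate (octa-O-acetate of 21) | O=C1Oc2cc(OC(C)=O)cc(OC(C)=O)c2[C@@H](c2ccc(OC(C)=O)cc2)[C@H]1[C@H]1C(=O)Oc2c(OC(C)=O)c(OC(C)=O)c(OC(C)=O)c(OC(C)=O)c2[C@H]1c1ccc(OC(C)=O)cc1
F3 | step 8 | (2,3,4,5-tetramethoxyphenyl)boronic acid | OB(O)c1cc(OC)c(OC)c(OC)c1OC
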